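## Retrosynthetic overview

1. Kazinol N ⇒ its bis-MOM ether; the prenyl group comes from an aryl bromide on ring B (Li/Br exchange, copper, prenyl bromide).
2. The 2,2-dimethyl-2H-pyran (ring C, the only ring that is built) ⇒ an aryl 1,1-dimethylpropargyl ether on the catechol oxygen para to the chain (propargyl Claisen, then oxa-6π closure). Rings A and B are bought as benzenes.
3. 1,3-Diarylpropane ⇒ dihydrochalcone ⇒ chalcone (copper hydride 1,4-reduction, then Et3SiH/TFA deoxygenation; both spare Ar–Br).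
4. Chalcone ⇒ Claisen–Schmidt aldol condensation of a ring A acetophenone (from 2,4-dihydroxyacetophenone) with a ring B 2-bromobenzaldehyde (from 2-bromo-4,5-dimethoxybenzaldehyde). This joins the two halves at C2–C3 of the propane chain.
5. Oxygen differentiation: PMB on the two phenols that end up free (lost in the TFA step, replaced by MOM); allyl on the oxygen that becomes the pyran oxygen.

Assumption: the target SMILES has no stereocentre and no stereogenic double bond, so Kazinol N is achiral; the route only has to control regiochemistry and the alkene geometry of intermediates.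

## Route

Step 1
Reactants: 1 2,4-dihydroxyacetophenone; 2 4-methoxybenzyl chloride
Product: 3 1-[2-hydroxy-4-(4-methoxybenzyloxy)phenyl]ethanone
Conditions: PMBCl (1.05 eq), K2CO3 (1.2 eq), acetone, reflux, 12 h
Reagents that add atoms: 4-methoxybenzyl chloride, COc1ccc(CCl)cc1
Why: Williamson etherification is selective for the 4-OH because the 2-OH is locked in a hydrogen bond to the acetyl carbonyl and is far less nucleophilic.

Step 2
Reactants: 3 1-[2-hydroxy-4-(4-methoxybenzyloxy)phenyl]ethanone; 4 iodomethane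
Product: 5 1-[2-methoxy-4-(4-methoxybenzyloxy)phenyl]ethanone
Conditions: MeI (3 eq), K2CO3 (3 eq), DMF, 40 °C
Reagents that add atoms: iodomethane, CI
Why: Williamson O-methylation of the remaining chelated phenol goes to completion in DMF with excess MeI, and the PMB ether and ketone are inert.

Step 3
Reactants: 6 2-bromo-4,5-dimethoxybenzaldehyde
Product: 8 2-bromo-4,5-dihydroxybenzaldehyde, via cyclic bromoborate 7 (not isolated)
Conditions: BBr3 (3 eq), CH2Cl2, −78 °C → rt; then H2O, 0 °C
Reagents that add atoms: none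
Why: BBr3 ether cleavage removes both methyl groups through a cyclic catechol borate that is hydrolysed on work-up, while the aryl bromide and the aldehyde survive.

Step 4
Reactants: 8 2-bromo-4,5-dihydroxybenzaldehyde; 9 allyl bromide
Product: 10 4-(allyloxy)-2-bromo-5-hydroxybenzaldehyde
Conditions: allyl bromide (1.05 eq), NaHCO3 (1.5 eq), DMF, 40 °C, 20 h
Reagents that add atoms: allyl bromide, C=CCBr
Why: Regioselective Williamson monoalkylation works because the 4-OH para to the formyl group is about two pKa units more acidic than the 5-OH, so the weak base NaHCO3 ionises and alkylates only that oxygen.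

Step 5
Reactants: 10 4-(allyloxy)-2-bromo-5-hydroxybenzaldehyde; 2 4-methoxybenzyl chloride
Product: 11 4-(allyloxy)-2-bromo-5-(4-methoxybenzyloxy)benzaldehyde
Conditions: PMBCl (1.2 eq), K2CO3 (2 eq), DMF, 50 °C
Reagents that add atoms: 4-methoxybenzyl chloride, COc1ccc(CCl)cc1
Why: Williamson etherification of the remaining phenol gives the two catechol oxygens orthogonal groups (allyl removable by palladium, PMB by acid).

Step 6
Reactants: 5 1-[2-methoxy-4-(4-methoxybenzyloxy)phenyl]ethanone; 11 4-(allyloxy)-2-bromo-5-(4-methoxybenzyloxy)benzaldehyde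
Product: 13 (E)-3-[4-(allyloxy)-2-bromo-5-(4-methoxybenzyloxy)phenyl]-1-[2-methoxy-4-(4-methoxybenzyloxy)phenyl]prop-2-en-1-one, via aldol adduct 12 (not isolated)
Conditions: KOH (50% aq, 5 eq), EtOH/THF 2:1, rt, 24 h
Reagents that add atoms: none
Why: In this Claisen–Schmidt (crossed aldol) condensation the methyl ketone enolate adds to the non-enolisable aldehyde and E1cB dehydration of the aldol gives the thermodynamically favoured E-enone; no stereocentre remains.

Step 7
Reactants: 13 the chalcone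
Product: 15 3-[4-(allyloxy)-2-bromo-5-(4-methoxybenzyloxy)phenyl]-1-[2-methoxy-4-(4-methoxybenzyloxy)phenyl]propan-1-one, via silyl enol ether 14 (not isolated)
Conditions: [(Ph3P)CuH]6 (5 mol%), PhMe2SiH (1.5 eq), toluene, rt; then 1 M HCl, THF, rt
Reagents that add atoms: none
Why: Copper hydride catalysed conjugate reduction (1,4-hydrosilylation) touches only the enone C=C and leaves the aryl bromide, the allyl ether and the benzylic PMB ethers that a palladium hydrogenation would destroy.

Step 8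
Reactants: 15 the dihydrochalcone
Product: 18 4-{3-[4-(allyloxy)-2-bromo-5-hydroxyphenyl]propyl}-3-methoxyphenol, via phenolic ketone 16 (not isolated), via benzylic alcohol 17 (not isolated)
Conditions: Et3SiH (8 eq), TFA/CH2Cl2 1:3, 0 °C → rt, 16 h
Reagents that add atoms: none
Why: Ionic hydrogenation reduces the ring A ketone to CH2 through a benzylic cation stabilised by the para and ortho oxygens, while TFA cleaves both PMB ethers and the silane traps the PMB cations; Ar–Br and the allyl ether are inert.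

Step 9
Reactants: 18 the bis-phenol; 19 chloromethyl methyl ether
Product: 20 1-(allyloxy)-5-bromo-2-(methoxymethoxy)-4-{3-[2-methoxy-4-(methoxymethoxy)phenyl]propyl}benzene
Conditions: MOMCl (3 eq), K2CO3 (4 eq), acetone, 0 °C → rt
Reagents that add atoms: chloromethyl methyl ether, COCCl
Why: Williamson-type MOM ether formation protects both phenols with a group that tolerates palladium, base, heat and organolithium and cannot migrate between the catechol oxygens.

Step 10
Reactants: 20 the bis-MOM allyl ether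
Product: 21 5-bromo-2-(methoxymethoxy)-4-{3-[2-methoxy-4-(methoxymethoxy)phenyl]propyl}phenol
Conditions: Pd(PPh3)4 (5 mol%), morpholine (5 eq), THF, rt
Reagents that add atoms: none
Why: In this Tsuji–Trost deallylation zerovalent palladium ionises the aryl allyl ether to a π-allyl complex that morpholine traps, and at room temperature the hindered electron-rich aryl bromide does not undergo oxidative addition.

Step 11
Reactants: 21 the phenol; 22 3-chloro-3-methylbut-1-yne
Product: 23 1-bromo-4-(methoxymethoxy)-2-{3-[2-methoxy-4-(methoxymethoxy)phenyl]propyl}-5-[(2-methylbut-3-yn-2-yl)oxy]benzene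
Conditions: 3-chloro-3-methylbut-1-yne (3 eq), DBU (3 eq), CuCl2 (1 mol%), MeCN, 0 °C → rt
Reagents that add atoms: 3-chloro-3-methylbut-1-yne, CC(C)(Cl)C#C
Why: Copper-catalysed propargylic O-alkylation (through a copper acetylide) makes the tertiary aryl propargyl ether under mild conditions where a direct SN2 reaction is impossible.

Step 12
Reactants: 23 the aryl propargyl ether
Product: 27 5-bromo-8-(methoxymethoxy)-6-{3-[2-methoxy-4-(methoxymethoxy)phenyl]propyl}-2,2-dimethyl-2H-chromene, via allenyl dienone 24 (not isolated), via allenylphenol 25 (not isolated), via quinone methide 26 (not isolated)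
Conditions: PhNEt2, 180 °C, 2 h
Reagents that add atoms: none
Why: Aromatic propargyl Claisen rearrangement to the only free ortho carbon, tautomerisation, 1,5-hydrogen shift and oxa-6π electrocyclisation build ring C with unambiguous regiochemistry.

Step 13
Reactants: 27 the bromochromene; 28 1-bromo-3-methylbut-2-ene (prenyl bromide)
Product: 31 8-(methoxymethoxy)-6-{3-[2-methoxy-4-(methoxymethoxy)phenyl]propyl}-2,2-dimethyl-5-(3-methylbut-2-en-1-yl)-2H-chromene, via aryllithium 29 (not isolated), via arylcopper 30 (not isolated)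
Conditions: n-BuLi (1.1 eq), THF, −78 °C; CuBr·SMe2 (1.2 eq), −78 → −40 °C; prenyl bromide (2 eq), −78 → 0 °C
Reagents that add atoms: 1-bromo-3-methylbut-2-ene, CC(C)=CCBr
Why: Lithium–bromine exchange, transmetalation to copper and SN2 allylic alkylation put the prenyl group exactly where the bromine was, and attack at the primary carbon avoids the quaternary reverse-prenyl isomer.

Step 14
Reactants: 31 the bis-MOM ether of Kazinol N
Product: 32 Kazinol N, 6-[3-(4-hydroxy-2-methoxyphenyl)propyl]-2,2-dimethyl-5-(3-methylbut-2-en-1-yl)-2H-chromen-8-ol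
Conditions: 3 M aq. HCl/MeOH 1:10, 40 °C, 3 h; NaHCO3 quench
Reagents that add atoms: none
Why: Acid-catalysed acetal cleavage (transacetalisation of MOM to methanol) is run dilute and mild; the prenyl group has no ortho hydroxyl to cyclise onto and a 2,2-dimethylchromene tolerates dilute HCl.

## Compound list

1 | 2,4-dihydroxyacetophenone | CC(=O)c1ccc(O)cc1O | starting material
2 | 4-methoxybenzyl chloride (PMBCl) | COc1ccc(CCl)cc1 | starting material
3 | 1-[2-hydroxy-4-(4-methoxybenzyloxy)phenyl]ethanone | CC(=O)c1ccc(OCc2ccc(OC)cc2)cc1O | intermediate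
4 | iodomethane | CI | starting material
5 | 1-[2-methoxy-4-(4-methoxybenzyloxy)phenyl]ethanone | CC(=O)c1ccc(OCc2ccc(OC)cc2)cc1OC | intermediate
6 | 2-bromo-4,5-dimethoxybenzaldehyde | COc1cc(Br)c(C=O)cc1OC | starting material
7 | 2,6-dibromo-1,3,2-benzodioxaborole-5-carbaldehyde (cyclic bromoborate, formed in the flask) | O=Cc1cc2OB(Br)Oc2cc1Br | intermediate
8 | 2-bromo-4,5-dihydroxybenzaldehyde | O=Cc1cc(O)c(O)cc1Br | intermediate
9 | allyl bromide | C=CCBr | starting material
10 | 4-(allyloxy)-2-bromo-5-hydroxybenzaldehyde | O=Cc1cc(O)c(OCC=C)cc1Br | intermediate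
11 | 4-(allyloxy)-2-bromo-5-(4-methoxybenzyloxy)benzaldehyde | O=Cc1cc(OCc2ccc(OC)cc2)c(OCC=C)cc1Br | intermediate
12 | rac-3-[4-(allyloxy)-2-bromo-5-(4-methoxybenzyloxy)phenyl]-3-hydroxy-1-[2-methoxy-4-(4-methoxybenzyloxy)phenyl]propan-1-one (aldol adduct, formed in the flask) | COc1ccc(COc2ccc(C(=O)CC(O)c3cc(OCc4ccc(OC)cc4)c(OCC=C)cc3Br)c(OC)c2)cc1 | intermediate
13 | (E)-3-[4-(allyloxy)-2-bromo-5-(4-methoxybenzyloxy)phenyl]-1-[2-methoxy-4-(4-methoxybenzyloxy)phenyl]prop-2-en-1-one | COc1ccc(COc2ccc(C(=O)/C=C/c3cc(OCc4ccc(OC)cc4)c(OCC=C)cc3Br)c(OC)c2)cc1 | intermediate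
14 | (Z)-dimethylphenylsilyl enol ether of ketone 15 (formed in the flask) | COc1ccc(COc2ccc(/C(O[Si](C)(C)c5ccccc5)=C/Cc3cc(OCc4ccc(OC)cc4)c(OCC=C)cc3Br)c(OC)c2)cc1 | intermediate
15 | 3-[4-(allyloxy)-2-bromo-5-(4-methoxybenzyloxy)phenyl]-1-[2-methoxy-4-(4-methoxybenzyloxy)phenyl]propan-1-one | COc1ccc(COc2ccc(C(=O)CCc3cc(OCc4ccc(OC)cc4)c(OCC=C)cc3Br)c(OC)c2)cc1 | intermediate
16 | 3-[4-(allyloxy)-2-bromo-5-hydroxyphenyl]-1-(4-hydroxy-2-methoxyphenyl)propan-1-one (formed in the flask) | COc1cc(O)ccc1C(=O)CCc1cc(O)c(OCC=C)cc1Br | intermediate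
17 | rac-2-(allyloxy)-4-bromo-5-[3-hydroxy-3-(4-hydroxy-2-methoxyphenyl)propyl]phenol (formed in the flask) | COc1cc(O)ccc1C(O)CCc1cc(O)c(OCC=C)cc1Br | intermediate
18 | 4-{3-[4-(allyloxy)-2-bromo-5-hydroxyphenyl]propyl}-3-methoxyphenol | COc1cc(O)ccc1CCCc1cc(O)c(OCC=C)cc1Br | intermediate
19 | chloromethyl methyl ether (MOMCl) | COCCl | starting material
20 | 1-(allyloxy)-5-bromo-2-(methoxymethoxy)-4-{3-[2-methoxy-4-(methoxymethoxy)phenyl]propyl}benzene | COCOc1ccc(CCCc2cc(OCOC)c(OCC=C)cc2Br)c(OC)c1 | intermediate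
21 | 5-bromo-2-(methoxymethoxy)-4-{3-[2-methoxy-4-(methoxymethoxy)phenyl]propyl}phenol | COCOc1ccc(CCCc2cc(OCOC)c(O)cc2Br)c(OC)c1 | intermediate
22 | 3-chloro-3-methylbut-1-yne | CC(C)(Cl)C#C | starting material
23 | 1-bromo-4-(methoxymethoxy)-2-{3-[2-methoxy-4-(methoxymethoxy)phenyl]propyl}-5-[(2-methylbut-3-yn-2-yl)oxy]benzene | COCOc1ccc(CCCc2cc(OCOC)c(OC(C)(C)C#C)cc2Br)c(OC)c1 | intermediate
24 | rac-5-bromo-2-(methoxymethoxy)-4-{3-[2-methoxy-4-(methoxymethoxy)phenyl]propyl}-6-(3-methylbuta-1,2-dien-1-yl)cyclohexa-2,4-dien-1-one (formed in the flask) | COCOc1ccc(CCCC2=C(Br)C(C=C=C(C)C)C(=O)C(OCOC)=C2)c(OC)c1 | intermediate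
25 | 3-bromo-6-(methoxymethoxy)-4-{3-[2-methoxy-4-(methoxymethoxy)phenyl]propyl}-2-(3-methylbuta-1,2-dien-1-yl)phenol (formed in the flask) | COCOc1ccc(CCCc2cc(OCOC)c(O)c(C=C=C(C)C)c2Br)c(OC)c1 | intermediate
26 | (6E)-5-bromo-2-(methoxymethoxy)-4-{3-[2-methoxy-4-(methoxymethoxy)phenyl]propyl}-6-(3-methylbut-2-en-1-ylidene)cyclohexa-2,4-dien-1-one, vinyl arm syn to C=O (formed in the flask) | COCOc1ccc(CCCC2=C(Br)/C(=C/C=C(C)C)C(=O)C(OCOC)=C2)c(OC)c1 | intermediate
27 | 5-bromo-8-(methoxymethoxy)-6-{3-[2-methoxy-4-(methoxymethoxy)phenyl]propyl}-2,2-dimethyl-2H-chromene | COCOc1ccc(CCCc2cc(OCOC)c3OC(C)(C)C=Cc3c2Br)c(OC)c1 | intermediate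
28 | 1-bromo-3-methylbut-2-ene (prenyl bromide) | CC(C)=CCBr | starting material
29 | [8-(methoxymethoxy)-6-{3-[2-methoxy-4-(methoxymethoxy)phenyl]propyl}-2,2-dimethyl-2H-chromen-5-yl]lithium (formed in the flask) | COCOc1ccc(CCCc2cc(OCOC)c3OC(C)(C)C=Cc3c2[Li])c(OC)c1 | intermediate
30 | [8-(methoxymethoxy)-6-{3-[2-methoxy-4-(methoxymethoxy)phenyl]propyl}-2,2-dimethyl-2H-chromen-5-yl]copper (formed in the flask) | COCOc1ccc(CCCc2cc(OCOC)c3OC(C)(C)C=Cc3c2[Cu])c(OC)c1 | intermediate
31 | 8-(methoxymethoxy)-6-{3-[2-methoxy-4-(methoxymethoxy)phenyl]propyl}-2,2-dimethyl-5-(3-methylbut-2-en-1-yl)-2H-chromene | COCOc1ccc(CCCc2cc(OCOC)c3OC(C)(C)C=Cc3c2CC=C(C)C)c(OC)c1 | intermediate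
32 | Kazinol N, 6-[3-(4-hydroxy-2-methoxyphenyl)propyl]-2,2-dimethyl-5-(3-methylbut-2-en-1-yl)-2H-chromen-8-ol (achiral) | COc1cc(O)ccc1CCCc1cc(O)c2c(c1CC=C(C)C)C=CC(C)(C)O2 | target

## Step count and risks

Total steps: 14 (ketone branch steps 1–2, aldehyde branch steps 3–5, then steps 6–14).
Longest linear sequence: 12 steps (steps 3–14, from 6).

The three steps most likely to fail:

Step 13 (prenylation of the bromochromene). The aryl metal sits between the propyl chain and the chromene vinyl carbon, so protonation to the debrominated arene or slow, unselective allylation can win. The fallback puts the prenyl group on before the pyran ring is annulated, while the bromide has a free ortho position. It sets out from 20. Lithium–bromine exchange (n-BuLi, THF, −78 °C), CuBr·SMe2 and prenyl bromide give 1-(allyloxy)-2-(methoxymethoxy)-4-{3-[2-methoxy-4-(methoxymethoxy)phenyl]propyl}-5-(3-methylbut-2-en-1-yl)benzene F3. Deallylation with Pd(PPh3)4 and morpholine, now with no aryl bromide present, gives the phenol 2-(methoxymethoxy)-4-{3-[2-methoxy-4-(methoxymethoxy)phenyl]propyl}-5-(3-methylbut-2-en-1-yl)phenol F4. Alkylation with 22 (DBU, CuCl2 cat., MeCN) gives the propargyl ether 4-(methoxymethoxy)-2-{3-[2-methoxy-4-(methoxymethoxy)phenyl]propyl}-1-(3-methylbut-2-en-1-yl)-5-[(2-methylbut-3-yn-2-yl)oxy]benzene F5. Heating in PhNEt2 at 180 °C closes the pyran onto the only free ortho carbon, next to the prenyl group, and the route is rejoined at 31.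

Step 8 (one-pot ketone deoxygenation and PMB loss). The chain benzylic cation can be captured by ring B to give a 1-arylindane, PMB cations can C-alkylate the electron-rich rings, or the ketone may reduce incompletely. The fallback removes the carbonyl without a carbocation. It sets out from 15. Condensation with TsNHNH2 (EtOH, cat. AcOH, 70 °C) gives the tosylhydrazone of 15 (E/Z mixture) F1. Catecholborane in CHCl3 at 0 °C, then NaOAc·3H2O at reflux, gives 1-(allyloxy)-5-bromo-2-(4-methoxybenzyloxy)-4-{3-[2-methoxy-4-(4-methoxybenzyloxy)phenyl]propyl}benzene F2. A short, cold PMB cleavage (TFA/CH2Cl2, Et3SiH, 0 °C, 20 min), now with no chain cation possible, rejoins the route at 18.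

Step 14 (acidic MOM removal with prenyl and chromene present). Markovnikov addition of methanol or water to the prenyl or chromene alkene is the danger. The fallback takes the MOM groups off before the prenyl group exists and finishes under neutral conditions. It sets out from 27. The same HCl/MeOH treatment gives 5-bromo-6-[3-(4-hydroxy-2-methoxyphenyl)propyl]-2,2-dimethyl-2H-chromen-8-ol F6. Stille coupling of this free bis-phenol with tributyl(3-methylbut-2-en-1-yl)stannane (Pd(PPh3)4, DMF, 100 °C) delivers the prenyl group at the bromine-bearing carbon, and the route is rejoined at the target 32.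

## Further compounds

F1 | step 8 | N'-{3-[4-(allyloxy)-2-bromo-5-(4-methoxybenzyloxy)phenyl]-1-[2-methoxy-4-(4-methoxybenzyloxy)phenyl]propylidene}-4-methylbenzenesulfonohydrazide | COc1ccc(COc2ccc(C(CCc3cc(OCc4ccc(OC)cc4)c(OCC=C)cc3Br)=NNS(=O)(=O)c3ccc(C)cc3)c(OC)c2)cc1
F2 | step 8 | 1-(allyloxy)-5-bromo-2-(4-methoxybenzyloxy)-4-{3-[2-methoxy-4-(4-methoxybenzyloxy)phenyl]propyl}benzene | COc1ccc(COc2ccc(CCCc3cc(OCc4ccc(OC)cc4)c(OCC=C)cc3Br)c(OC)c2)cc1
F3 | step 13 | 1-(allyloxy)-2-(methoxymethoxy)-4-{3-[2-methoxy-4-(methoxymethoxy)phenyl]propyl}-5-(3-methylbut-2-en-1-yl)benzene | COCOc1ccc(CCCc2cc(OCOC)c(OCC=C)cc2CC=C(C)C)c(OC)c1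
F4 | step 13 | 2-(methoxymethoxy)-4-{3-[2-methoxy-4-(methoxymethoxy)phenyl]propyl}-5-(3-methylbut-2-en-1-yl)phenol | COCOc1ccc(CCCc2cc(OCOC)c(O)cc2CC=C(C)C)c(OC)c1
F5 | step 13 | 4-(methoxymethoxy)-2-{3-[2-methoxy-4-(methoxymethoxy)phenyl]propyl}-1-(3-methylbut-2-en-1-yl)-5-[(2-methylbut-3-yn-2-yl)oxy]benzene | COCOc1ccc(CCCc2cc(OCOC)c(OC(C)(C)C#C)cc2CC=C(C)C)c(OC)c1
F6 | step 14 | 5-bromo-6-[3-(4-hydroxy-2-methoxyphenyl)propyl]-2,2-dimethyl-2H-chromen-8-ol | COc1cc(O)ccc1CCCc1cc(O)c2OC(C)(C)C=Cc2c1Br
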